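**Retrosynthetic overview**

1. Numbering used in the text only: ring D = C2–C6 (C2 sp2, C3 H2, C4 carbinol, C5 CH–CH3, C6 H); ring C = C1(CH3)=C2, C6, C7(OH), C8(CH3), C17, C18, C19; ring B = C8–C11, C16, C17; ring A = C11–C16 (C14 gem-dimethyl); α = face of the C11 methyl, β = face of C16–H.
2. Enabling feature: ring D is an alkylidenecyclopentane. The tetrasubstituted C1=C2 bond is exocyclic to ring D and C2 is flanked by C3H2 and C6H, which is the retron of a palladium–trimethylenemethane (3+2) cycloaddition. C7–OH sits next to C6 and cis to the C5 methyl, so the two-carbon partner C4–C5 can be delivered from C7–O as an acrylate ester.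
3. Key disconnection: C3–C4 and C5–C6 in one intramolecular cycloaddition of a ring-C 2-(silylmethyl)allyl ester (tricycle 32 to pentacycle 33). The C5 methyl is carried as a temporary γ-lactone carbonyl and the C4 hydroxyl as a boronate; C4, C5 and C6 are set from C7.
4. Ring C (third): ring-closing metathesis to the C1=C19 enone on a diene built by an Evans glycolate aldol (C6, C7 by auxiliary) and isopropenyl addition; conjugate reduction/enol triflation and Kumada coupling then install the allylsilane.
5. Rings A/B (first): ring A is bought; a chiral-imine Michael addition/Robinson annulation sets C11 and forms ring B; reductive alkylation (C16, C17) and directed cyclopropanation/hydrogenolysis (C8) relay it. Ring order: A, B, C, then D with the temporary lactone.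

Key step: step 23

**Route**

Step 1
Reactants: 1 3,3-dimethylcyclohexanone
Product: 3 2,5,5-trimethylcyclohexanone (racemic), via lithium 5,5-dimethylcyclohex-1-en-1-olate 2 (not isolated)
Conditions: LiN(i-Pr)2, THF, −78 °C; then CH3I, −78 to 0 °C
Reagents that add atoms: iodomethane, CI
Why: Kinetic enolate alkylation, in which the amide base removes the less hindered C6 proton (the C2 methylene is neopentyl) and methylation there gives the 2,5,5-pattern; the new stereocentre is racemic and is re-set in step 2.

Step 2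
Reactants: 3 2,5,5-trimethylcyclohexanone
Product: 6 (2S)-2,5,5-trimethyl-2-(3-oxobutyl)cyclohexan-1-one, via (R)-1-phenylethyl imine 4 (not isolated), via Michael adduct imine 5 (not isolated)
Conditions: (R)-1-phenylethylamine, TsOH (cat.), toluene, reflux (Dean–Stark); then CH2=CHCOCH3, THF, 25 °C; then 10% aq. AcOH, 25 °C
Reagents that add atoms: methyl vinyl ketone, CC(=O)C=C; water, O
Why: Chiral-imine Michael addition (deracemising alkylation of a 2-alkylcyclohexanone), in which the imine reacts through its more substituted secondary enamine tautomer in a cyclic aza-ene-like transition state on the face away from the phenyl group, so the auxiliary amine sets the quaternary centre (C11), the (R)-amine being expected to give the (S)-adduct as in the parent 2-methylcyclohexanone series, and mild acid hydrolysis frees the diketone.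

Step 3
Reactants: 6 (2S)-2,5,5-trimethyl-2-(3-oxobutyl)cyclohexan-1-one
Product: 7 (4aS)-4a,7,7-trimethyl-4,4a,5,6,7,8-hexahydronaphthalen-2(3H)-one
Conditions: NaOMe, CH3OH, 60 °C
Reagents that add atoms: none
Why: Intramolecular aldol condensation (ring-closing half of a Robinson annulation) of the methyl ketone onto the ring carbonyl forms ring B as the conjugated enone without touching the quaternary centre.

Step 4
Reactants: 7 (4aS)-4a,7,7-trimethyl-4,4a,5,6,7,8-hexahydronaphthalen-2(3H)-one
Product: 9 methyl 2-[(1S,4aS,8aS)-4a,7,7-trimethyl-2-oxodecahydronaphthalen-1-yl]acetate, via lithium enolate 8 (not isolated)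
Conditions: Li, liquid NH3/THF, t-BuOH (1 equiv), −78 °C; evaporate NH3; then BrCH2CO2CH3, THF, −78 to 0 °C
Reagents that add atoms: methyl bromoacetate, COC(=O)CBr
Why: Dissolving-metal reductive alkylation of an enone, in which protonation at the β-carbon gives the trans ring fusion (C16–H anti to the axial C11 methyl) and the regiodefined enolate is alkylated at C17 on the face away from that methyl, placing the acetate arm equatorial (also the thermodynamic epimer next to the ketone).

Step 5
Reactants: 9 methyl 2-[(1S,4aS,8aS)-4a,7,7-trimethyl-2-oxodecahydronaphthalen-1-yl]acetate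
Product: 11 C8=C9 enol triflate of 9, via C8=C9 lithium enolate 10 (not isolated)
Conditions: LiN(SiMe3)2, THF, −78 °C; then PhNTf2, −78 to 0 °C
Reagents that add atoms: N-phenylbis(trifluoromethanesulfonimide), O=S(=O)(N(c1ccccc1)S(=O)(=O)C(F)(F)F)C(F)(F)F
Why: Kinetic deprotonation at the C9 methylene (the ketone is more acidic than the ester and C17–H is tertiary and hindered) followed by O-sulfonylation gives the C8=C9 enol triflate with no change at any stereocentre.

Step 6
Reactants: 11 C8=C9 enol triflate
Product: 12 unsaturated diester (methyl ester C7 on the C8=C9 alkene; C17–CH2CO2CH3)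
Conditions: CO (1 atm), CH3OH, Pd(OAc)2 (5 mol %), PPh3, Et3N, DMF, 60 °C
Reagents that add atoms: carbon monoxide, [C-]#[O+]; methanol, CO
Why: Palladium-catalysed alkoxycarbonylation of an enol triflate (oxidative addition, CO insertion, methanolysis) installs C7 at the ester level on the C8=C9 alkene.

Step 7
Reactants: 12 unsaturated diester
Product: 13 allylic diol (C7H2OH on C8=C9; C17–CH2CH2OH)
Conditions: i-Bu2AlH (5 equiv), CH2Cl2, −78 to 0 °C
Reagents that add atoms: none
Why: Hydride reduction of both esters, the conjugated one giving the allylic alcohol by 1,2-reduction and the saturated one the primary alcohol.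

Step 8
Reactants: 13 allylic diol
Product: 14 8β,9β-methano (cyclopropane) diol
Conditions: Et2Zn, CH2I2, CH2Cl2, 0 to 25 °C
Reagents that add atoms: diiodomethane, ICI
Why: Hydroxyl-directed Simmons–Smith cyclopropanation, in which the zinc carbenoid bound to the allylic alkoxide adds to the C8=C9 alkene from the β-face because the axial C11 methyl shields the α-face of this octalin, which fixes the future C8 methyl carbon on the β-face.

Step 9
Reactants: 14 cyclopropane diol
Product: 15 diol with β-methyl at C8 (C7H2OH; C17–CH2CH2OH)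
Conditions: H2 (3 atm), PtO2, AcOH, 25 °C
Reagents that add atoms: none
Why: Catalytic hydrogenolysis of a cyclopropane cleaves the least substituted bond (C9–CH2), so the methylene stays on C8 as the β-methyl with the C8 configuration of step 8 retained, giving the quaternary centre with C7 equatorial.

Step 10
Reactants: 15 diol
Product: 16 dialdehyde (C7 and C19 aldehydes)
Conditions: Dess–Martin periodinane, NaHCO3, CH2Cl2, 25 °C
Reagents that add atoms: none
Why: Dess–Martin oxidation of both primary alcohols under buffered, non-epimerising conditions, the C7 aldehyde having no α-hydrogen.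

Step 11
Reactants: 16 dialdehyde
Product: 17 C7 aldehyde with C17 allyl group
Conditions: Ph3PCH3Br, KOt-Bu, THF, 0 °C; then 16 (1.0 equiv of ylide), −78 to 0 °C
Reagents that add atoms: methyltriphenylphosphonium bromide, C[P+](c1ccccc1)(c1ccccc1)c1ccccc1.[Br-]
Why: Wittig methylenation with one equivalent of ylide, in which the unhindered C19 aldehyde reacts while the neopentyl C7 aldehyde on the quaternary C8 is much slower, so the allyl group is formed and the C7 aldehyde is kept.

Step 12
Reactants: 18 (R)-4-benzyloxazolidin-2-one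
Product: 19 (R)-4-benzyl-3-[(benzyloxy)acetyl]oxazolidin-2-one
Conditions: BnOCH2COCl, Et3N, DMAP (cat.), CH2Cl2, 0 to 25 °C
Reagents that add atoms: benzyloxyacetyl chloride, O=C(Cl)COCc1ccccc1
Why: N-acylation of the oxazolidinone with the acid chloride under DMAP catalysis gives the glycolate imide without touching the auxiliary stereocentre.

Step 13
Reactants: 17 C7 aldehyde with C17 allyl group; 19 (R)-4-benzyl-3-[(benzyloxy)acetyl]oxazolidin-2-one
Product: 21 syn aldol adduct, (2R,3S)-2-benzyloxy-3-hydroxyacyl oxazolidinone (C6–OBn, C7–OH), via (Z)-dibutylboron enolate 20 (not isolated)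
Conditions: 19, Bu2BOTf, Et3N, CH2Cl2, −78 to 0 °C; then 17, −78 to 0 °C; pH 7 buffer, CH3OH, 30% H2O2
Reagents that add atoms: none
Why: Evans syn aldol reaction, in which the (Z)-boron enolate reacts through a chair Zimmerman–Traxler transition state on the enolate face away from the benzyl group of the (R)-auxiliary, which sets C6 (benzyloxy) and C7 (hydroxyl) as the (2R,3S) syn pair by reagent control over the hindered aldehyde.

Step 14
Reactants: 21 syn aldol adduct
Product: 22 Weinreb amide (C6–OBn, C7–OH)
Conditions: CH3NH(OCH3)·HCl, AlMe3, CH2Cl2, 0 to 25 °C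
Reagents that add atoms: N,O-dimethylhydroxylamine hydrochloride, CNOC.Cl
Why: Aluminium amide transamidation of the imide, assisted by the free β-hydroxyl, gives the Weinreb amide and releases the auxiliary without retro-aldol cleavage.

Step 15
Reactants: 22 Weinreb amide
Product: 23 C7 triethylsilyl ether of 22
Conditions: Et3SiOTf, 2,6-lutidine, CH2Cl2, −78 to 0 °C
Reagents that add atoms: triethylsilyl trifluoromethanesulfonate, CC[Si](CC)(CC)OS(=O)(=O)C(F)(F)F
Why: Silylation of the hindered secondary alcohol with the silyl triflate protects C7–OH against retro-aldol cleavage in the following steps.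

Step 16
Reactants: 23 silyl ether Weinreb amide
Product: 24 isopropenyl ketone (diene for ring closure)
Conditions: CH2=C(CH3)MgBr, THF, 0 °C
Reagents that add atoms: isopropenylmagnesium bromide, CC(=C)[Mg]Br
Why: Grignard addition to the Weinreb amide stops at the chelated tetrahedral intermediate and gives the isopropenyl ketone on work-up, which brings in C1 and its methyl group.

Step 17
Reactants: 24 isopropenyl ketone
Product: 25 tricyclic enone (C2 ketone, C1=C19; C6 β-OBn, C7 α-OSiEt3)
Conditions: second-generation Grubbs catalyst RuCl2(=CHPh)(PCy3)(H2IMes) (10 mol %), toluene (0.002 M), 80 °C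
Reagents that add atoms: none
Why: Ring-closing metathesis between the allyl group and the isopropenyl ketone forms ring C as the α-methyl enone, the two arms being held trans-diequatorial on ring B, with loss of ethylene and no new stereocentre.

Step 18
Reactants: 25 tricyclic enone
Product: 27 tetrasubstituted enol triflate (C1=C2–OTf), via C1=C2 lithium enolate 26 (not isolated)
Conditions: LiBH(s-Bu)3, THF, −78 °C; then PhNTf2, −78 to 25 °C
Reagents that add atoms: N-phenylbis(trifluoromethanesulfonimide), O=S(=O)(N(c1ccccc1)S(=O)(=O)C(F)(F)F)C(F)(F)F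
Why: Conjugate (1,4) hydride reduction of the enone gives the C1=C2 enolate regiospecifically and O-triflation traps it as the tetrasubstituted enol triflate before it can equilibrate toward C6.

Step 19
Reactants: 27 enol triflate
Product: 28 diol triflate (C6 β-OH, C7 α-OH)
Conditions: BCl3, CH2Cl2, −78 to −20 °C; then CH3OH
Reagents that add atoms: none
Why: Lewis acid cleavage of the benzyl ether with BCl3 and methanolysis of the silyl ether by the HCl formed on quenching free both hydroxyls while the electron-poor enol triflate is inert.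

Step 20
Reactants: 28 diol triflate
Product: 29 allylsilane diol (C2–CH2SiMe3 on the C1=C2 alkene)
Conditions: Me3SiCH2MgCl (5 equiv), Pd(PPh3)4 (5 mol %), THF, 25 to 50 °C; aq. NH4Cl
Reagents that add atoms: (trimethylsilyl)methylmagnesium chloride, C[Si](C)(C)C[Mg]Cl
Why: Kumada cross-coupling of the enol triflate with the silylmethyl Grignard reagent (the diol carried as its magnesium alkoxide) installs C3 as the allylsilane on the tetrasubstituted alkene, with neutral work-up to avoid protodesilylation.

Step 21
Reactants: 30 ethyl (E)-3-(4,4,5,5-tetramethyl-1,3,2-dioxaborolan-2-yl)acrylate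
Product: 31 (E)-3-(4,4,5,5-tetramethyl-1,3,2-dioxaborolan-2-yl)acrylic acid
Conditions: Me3SnOH, ClCH2CH2Cl, 80 °C; then 1 M HCl
Reagents that add atoms: trimethyltin hydroxide, C[Sn](C)(C)O
Why: Mild ester hydrolysis with trimethyltin hydroxide cleaves the ethyl ester without conjugate addition or loss of the pinacol boronate and keeps the alkene geometry.

Step 22
Reactants: 29 allylsilane diol; 31 (E)-3-(pinacolboryl)acrylic acid
Product: 32 bis[(E)-3-(pinacolboryl)acrylate] of 29
Conditions: 31 (3 equiv), EDC·HCl, DMAP, CH2Cl2, 25 to 40 °C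
Reagents that add atoms: none
Why: Steglich esterification of both secondary hydroxyls (carbodiimide activation, DMAP acyl transfer) gives the bis-ester in which the allylic C6 ester will be the leaving group and the C7 ester the tethered acceptor, with no stereocentre touched.

Step 23
Reactants: 32 bis[(E)-3-(pinacolboryl)acrylate]
Product: 33 pentacyclic boronate lactone (ring D closed; C4 α-Bpin, C5 carboxyl lactonised onto C7–O, C6 α-H)
Conditions: Pd(OAc)2 (10 mol %), P(O-i-Pr)3 (60 mol %), toluene (0.005 M), 100 °C
Reagents that add atoms: none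
Why: Zerovalent palladium ionises the only allylic ester (C6–O) anti to the leaving group, the expelled carboxylate removes the silyl group, and the zwitterionic trimethylenemethane–palladium complex (C3, C2, C6, with the C1 terminus locked in ring C) adds through C3 to the β-carbon C4 of the acrylate held on C7–O, after which the ester enolate carbon C5 attacks the π-allyl terminus C6 on the face away from palladium. The closest known reaction type is the palladium-catalysed trimethylenemethane (3+2) cycloaddition of 2-(silylmethyl)allyl esters with enoates in its intramolecular form; here the ester carbonyl lies inside the tether. Ring D closes by conjugate addition followed by five-membered C-allylation, and the same C5–C6 bond closes the temporary γ-lactone, which can only be cis-fused to ring D. C6 is set by C7, because the three-atom tether lets C5 reach only the face of the allyl unit that carries the C7–O bond (C7–H eclipsing the allyl plane, the A(1,3) minimum), which is also the face of the departed carboxylate (net retention by double inversion); C5 is fixed cis to C6 by the lactone ring, and C4 follows from the E geometry of the acrylate (boron trans to the carbonyl carbon), which is also the more stable arrangement. The step needs regioselectivity among the three termini and chemoselective ionisation: C1 is fully substituted and out of reach of the tether, so closure occurs at C6, and only the C6 ester is allylic, so the C7 ester survives as the acceptor.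

Step 24
Reactants: 33 pentacyclic boronate lactone
Product: 34 C4 α-hydroxy lactone
Conditions: NaBO3·4H2O, THF/H2O (1:1), 25 °C
Reagents that add atoms: sodium perborate tetrahydrate, O[B-]1(O)OO[B-](O)(O)OO1.[Na+].[Na+]
Why: Oxidation of the secondary alkylboronate with perborate proceeds by 1,2-migration with retention, so C4–O keeps the α-configuration set in step 23, and this nucleophilic oxidant attacks neither the alkene nor the lactone.

Step 25
Reactants: 34 C4 α-hydroxy lactone
Product: 35 lactol (anomeric mixture)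
Conditions: i-Bu2AlH (3 equiv), CH2Cl2, −78 °C
Reagents that add atoms: none
Why: Half-reduction of the γ-lactone with i-Bu2AlH at low temperature stops at the lactol through the stable tetrahedral aluminium alkoxide, the free hydroxyl being carried as its alkoxide.

Step 26
Reactants: 35 lactol
Product: 37 target diol (C4 α-OH, C5 β-CH3, C6 α-H, C7 α-OH), via tosylhydrazone 36 (not isolated)
Conditions: TsNHNH2, CH3OH, 50 °C; then catecholborane, CHCl3, 0 °C; then NaOAc·3H2O, 60 °C
Reagents that add atoms: none
Why: Condensation of the open hydroxy aldehyde form of the lactol with tosylhydrazide, catecholborane reduction of the tosylhydrazone and acetate-induced loss of sulfinate and nitrogen (Caglioti-type deoxygenation) turn the aldehyde carbon into the C5 methyl group and free C7–OH under conditions that should neither epimerise C5 nor move the alkene.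

**Compound list**

1 | 3,3-dimethylcyclohexanone | CC1(C)CCCC(=O)C1 | starting material
2 | lithium 5,5-dimethylcyclohex-1-en-1-olate | [Li]OC1=CCCC(C)(C)C1 | intermediate
3 | 2,5,5-trimethylcyclohexanone (racemic) | CC1CCC(C)(C)CC1=O | intermediate
4 | 2,5,5-trimethyl-N-[(1R)-1-phenylethyl]cyclohexan-1-imine | CC1CCC(C)(C)CC1=N[C@H](C)c1ccccc1 | intermediate
5 | N-[(1R)-1-phenylethyl]imine of 6 (Michael adduct) | CC(=O)CC[C@]1(C)CCC(C)(C)CC1=N[C@H](C)c1ccccc1 | intermediate
6 | (2S)-2,5,5-trimethyl-2-(3-oxobutyl)cyclohexan-1-one | CC(=O)CC[C@]1(C)CCC(C)(C)CC1=O | intermediate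
7 | (4aS)-4a,7,7-trimethyl-4,4a,5,6,7,8-hexahydronaphthalen-2(3H)-one | O=C1C=C2CC(C)(C)CC[C@@]2(C)CC1 | intermediate
8 | lithium enolate (C8–OLi, C8=C17) of the trans-fused decalone | [Li]OC=1CC[C@]2(C)CCC(C)(C)C[C@H]2C=1 | intermediate
9 | methyl 2-[(1S,4aS,8aS)-4a,7,7-trimethyl-2-oxodecahydronaphthalen-1-yl]acetate (trans-fused, arm equatorial) | O=C1CC[C@]2(C)CCC(C)(C)C[C@H]2[C@@H]1CC(=O)OC | intermediate
10 | lithium enolate of 9 toward C9 (C8=C9) | [Li]OC1=CC[C@]2(C)CCC(C)(C)C[C@H]2[C@@H]1CC(=O)OC | intermediate
11 | C8=C9 enol triflate of 9 | O=S(=O)(OC1=CC[C@]2(C)CCC(C)(C)C[C@H]2[C@@H]1CC(=O)OC)C(F)(F)F | intermediate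
12 | unsaturated diester (C7 methyl ester on C8=C9; C17–CH2CO2CH3) | COC(=O)C1=CC[C@]2(C)CCC(C)(C)C[C@H]2[C@@H]1CC(=O)OC | intermediate
13 | allylic diol (C7H2OH on C8=C9; C17–CH2CH2OH) | OCC1=CC[C@]2(C)CCC(C)(C)C[C@H]2[C@@H]1CCO | intermediate
14 | 8β,9β-methano diol (cyclopropane on the β-face) | OC[C@@]12C[C@@H]1C[C@]1(C)CCC(C)(C)C[C@H]1[C@@H]2CCO | intermediate
15 | diol with quaternary C8 (β-CH3, C7H2OH α-equatorial; C17–CH2CH2OH β) | OC[C@@]1(C)CC[C@]2(C)CCC(C)(C)C[C@H]2[C@@H]1CCO | intermediate
16 | dialdehyde (C7 and C19) | O=C[C@@]1(C)CC[C@]2(C)CCC(C)(C)C[C@H]2[C@@H]1CC=O | intermediate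
17 | C7 aldehyde with C17 allyl group | O=C[C@@]1(C)CC[C@]2(C)CCC(C)(C)C[C@H]2[C@@H]1CC=C | intermediate
18 | (R)-4-benzyloxazolidin-2-one | O=C1N[C@H](Cc2ccccc2)CO1 | starting material
19 | (R)-4-benzyl-3-[(benzyloxy)acetyl]oxazolidin-2-one | O=C(COCc1ccccc1)N1[C@H](Cc2ccccc2)COC1=O | intermediate
20 | (Z)-dibutylboron enolate of 19 | CCCCB(CCCC)O/C(=C\OCc1ccccc1)N1[C@H](Cc2ccccc2)COC1=O | intermediate
21 | syn aldol adduct, (2R,3S)-2-benzyloxy-3-hydroxyacyl imide (C6–OBn, C7–OH) | O=C([C@H](OCc1ccccc1)[C@@H](O)[C@@]1(C)CC[C@]2(C)CCC(C)(C)C[C@H]2[C@@H]1CC=C)N1[C@H](Cc2ccccc2)COC1=O | intermediate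
22 | Weinreb amide, (2R,3S)-2-benzyloxy-3-hydroxy | CON(C)C(=O)[C@H](OCc1ccccc1)[C@@H](O)[C@@]1(C)CC[C@]2(C)CCC(C)(C)C[C@H]2[C@@H]1CC=C | intermediate
23 | C7 triethylsilyl ether of 22 | CON(C)C(=O)[C@H](OCc1ccccc1)[C@@H](O[Si](CC)(CC)CC)[C@@]1(C)CC[C@]2(C)CCC(C)(C)C[C@H]2[C@@H]1CC=C | intermediate
24 | isopropenyl ketone (C2 ketone; C6–OBn, C7–OSiEt3; C17 allyl) | CC(=C)C(=O)[C@H](OCc1ccccc1)[C@@H](O[Si](CC)(CC)CC)[C@@]1(C)CC[C@]2(C)CCC(C)(C)C[C@H]2[C@@H]1CC=C | intermediate
25 | tricyclic enone (ring C closed; C2 ketone, C1=C19; C6 β-OBn, C7 α-OSiEt3) | O=C1[C@H](OCc2ccccc2)[C@@H](O[Si](CC)(CC)CC)[C@@]2(C)CC[C@]3(C)CCC(C)(C)C[C@H]3[C@@H]2C/C=C1/C | intermediate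
26 | lithium enolate (C2–OLi, C1=C2) | C/C1=C(\O[Li])[C@H](OCc2ccccc2)[C@@H](O[Si](CC)(CC)CC)[C@@]2(C)CC[C@]3(C)CCC(C)(C)C[C@H]3[C@@H]2CC1 | intermediate
27 | tetrasubstituted enol triflate (C1=C2–OTf; C6 β-OBn, C7 α-OSiEt3) | C/C1=C(\OS(=O)(=O)C(F)(F)F)[C@H](OCc2ccccc2)[C@@H](O[Si](CC)(CC)CC)[C@@]2(C)CC[C@]3(C)CCC(C)(C)C[C@H]3[C@@H]2CC1 | intermediate
28 | diol triflate (C6 β-OH, C7 α-OH) | C/C1=C(\OS(=O)(=O)C(F)(F)F)[C@H](O)[C@@H](O)[C@@]2(C)CC[C@]3(C)CCC(C)(C)C[C@H]3[C@@H]2CC1 | intermediate
29 | allylsilane diol (C2–CH2SiMe3; C6 β-OH, C7 α-OH) | C/C1=C(\C[Si](C)(C)C)[C@H](O)[C@@H](O)[C@@]2(C)CC[C@]3(C)CCC(C)(C)C[C@H]3[C@@H]2CC1 | intermediate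
30 | ethyl (E)-3-(4,4,5,5-tetramethyl-1,3,2-dioxaborolan-2-yl)acrylate | CCOC(=O)/C=C/B1OC(C)(C)C(C)(C)O1 | starting material
31 | (E)-3-(4,4,5,5-tetramethyl-1,3,2-dioxaborolan-2-yl)acrylic acid | OC(=O)/C=C/B1OC(C)(C)C(C)(C)O1 | intermediate
32 | bis[(E)-3-(pinacolboryl)acrylate] of 29 (C6 β-ester, C7 α-ester) | C/C1=C(\C[Si](C)(C)C)[C@H](OC(=O)/C=C/B2OC(C)(C)C(C)(C)O2)[C@@H](OC(=O)/C=C/B2OC(C)(C)C(C)(C)O2)[C@@]2(C)CC[C@]3(C)CCC(C)(C)C[C@H]3[C@@H]2CC1 | intermediate
33 | pentacyclic boronate lactone (C4 α-Bpin; C5 carbonyl lactonised to C7–O, cis-fused to ring D; C6 α-H) | C/C1=C2\C[C@@H](B3OC(C)(C)C(C)(C)O3)[C@H](C(=O)O4)[C@@H]2[C@@H]4[C@@]2(C)CC[C@]3(C)CCC(C)(C)C[C@H]3[C@@H]2CC1 | intermediate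
34 | C4 α-hydroxy lactone | C/C1=C2\C[C@@H](O)[C@H](C(=O)O4)[C@@H]2[C@@H]4[C@@]2(C)CC[C@]3(C)CCC(C)(C)C[C@H]3[C@@H]2CC1 | intermediate
35 | lactol (anomeric mixture) | C/C1=C2\C[C@@H](O)[C@H](C(O)O4)[C@@H]2[C@@H]4[C@@]2(C)CC[C@]3(C)CCC(C)(C)C[C@H]3[C@@H]2CC1 | intermediate
36 | tosylhydrazone of the ring-opened hydroxy aldehyde | C/C1=C2\C[C@@H](O)[C@H](C=NNS(=O)(=O)c3ccc(C)cc3)[C@@H]2[C@@H](O)[C@@]2(C)CC[C@]3(C)CCC(C)(C)C[C@H]3[C@@H]2CC1 | intermediate
37 | target diol (C4 α-OH, C5 β-CH3, C6 α-H, C7 α-OH, C8 β-CH3, C11 α-CH3, C16 β-H, C17 α-H) | C/C1=C2\C[C@@H](O)[C@H](C)[C@@H]2[C@@H](O)[C@@]2(C)CC[C@]3(C)CCC(C)(C)C[C@H]3[C@@H]2CC1 | target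

**Step count and risks**

Total step count: 26. Longest linear sequence: 24 steps (steps 1–11, 13–20, 22–26, from 1 to 37); steps 12 and 21 are side branches.

Steps most likely to fail:

1. Step 23 (cycloaddition). The conjugate addition to the β-substituted acrylate must pass through the s-cis ester geometry and may be slower than protodesilylation of the palladium complex; the alkenyl boronate may also be lost by transmetalation. The fallback changes the acceptor and the way the C4 oxygen is brought in; it sets out from 29 and returns at 34.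
   - Esterification of 29 with mono-tert-butyl fumarate (EDC·HCl, DMAP) would give the bis(tert-butyl fumarate) F1.
   - The same Pd(OAc)2/P(O-i-Pr)3 cycloaddition, now with a doubly activated fumarate (a well-precedented acceptor class), would give the C4 tert-butyl ester lactone F2, with C5 and C6 set as before and the C4 ester trans to the lactone carbonyl.
   - Me3SiOTf/2,6-lutidine would cleave the tert-butyl ester to the acid F3.
   - Coupling with N-hydroxypyridine-2-thione (N,N′-dicyclohexylcarbodiimide, dark) would give the Barton ester F4.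
   - Barton decarboxylative oxygenation (O2, t-BuSH, visible light) would give the C4 hydroperoxide F5; the C4 radical is expected to be trapped on the face away from the neighbouring lactone carbon, that is α.
   - Reduction with PPh3 would give 34.

2. Step 17 (ring-closing metathesis). The electron-poor 1,1-disubstituted alkene may dimerise or fail to close to the trisubstituted eight-membered enone. The fallback closes ring C by olefination instead; it sets out from 23 and returns at 25.
   - Addition of LiCH(CH3)P(O)(OEt)2 to the Weinreb amide would give the β-ketophosphonate F6.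
   - Ozonolysis of the terminal alkene (O3, CH2Cl2/CH3OH, −78 °C; PPh3) would give the aldehyde F7.
   - Intramolecular Horner–Wadsworth–Emmons reaction under Masamune–Roush conditions (LiCl, i-Pr2NEt, CH3CN, high dilution) would give 25.

3. Step 18 (conjugate reduction/triflation). Competing 1,2-reduction of the twisted medium-ring enone, or proton transfer of the enolate before trapping, would erode the regiodefined enol triflate. The fallback separates the two events through an isolable enol silane; it sets out from 25 and returns at 27.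
   - Copper hydride-catalysed 1,4-hydrosilylation ([(Ph3P)CuH]6 (cat.), PhMe2SiH, toluene) would give the dimethylphenylsilyl enol ether F8.
   - Cleavage with MeLi (THF, 0 °C) to the lithium enolate and triflation with PhNTf2 would give 27.

Further compounds
F1 | step 23 | bis(tert-butyl fumarate) of 29 | C/C1=C(\C[Si](C)(C)C)[C@H](OC(=O)/C=C/C(=O)OC(C)(C)C)[C@@H](OC(=O)/C=C/C(=O)OC(C)(C)C)[C@@]2(C)CC[C@]3(C)CCC(C)(C)C[C@H]3[C@@H]2CC1
F2 | step 23 | C4 α-tert-butyl ester lactone | C/C1=C2\C[C@@H](C(=O)OC(C)(C)C)[C@H](C(=O)O4)[C@@H]2[C@@H]4[C@@]2(C)CC[C@]3(C)CCC(C)(C)C[C@H]3[C@@H]2CC1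
F3 | step 23 | C4 α-carboxylic acid lactone | C/C1=C2\C[C@@H](C(=O)O)[C@H](C(=O)O4)[C@@H]2[C@@H]4[C@@]2(C)CC[C@]3(C)CCC(C)(C)C[C@H]3[C@@H]2CC1
F4 | step 23 | Barton ester (2-thioxopyridin-1-yl ester) of F3 | C/C1=C2\C[C@@H](C(=O)ON5C=CC=CC5=S)[C@H](C(=O)O4)[C@@H]2[C@@H]4[C@@]2(C)CC[C@]3(C)CCC(C)(C)C[C@H]3[C@@H]2CC1
F5 | step 23 | C4 α-hydroperoxide lactone | C/C1=C2\C[C@@H](OO)[C@H](C(=O)O4)[C@@H]2[C@@H]4[C@@]2(C)CC[C@]3(C)CCC(C)(C)C[C@H]3[C@@H]2CC1
F6 | step 17 | β-ketophosphonate (diethyl phosphonate at C1; C17 allyl) | CCOP(=O)(OCC)C(C)C(=O)[C@H](OCc1ccccc1)[C@@H](O[Si](CC)(CC)CC)[C@@]1(C)CC[C@]2(C)CCC(C)(C)C[C@H]2[C@@H]1CC=C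
F7 | step 17 | β-ketophosphonate C19 aldehyde | CCOP(=O)(OCC)C(C)C(=O)[C@H](OCc1ccccc1)[C@@H](O[Si](CC)(CC)CC)[C@@]1(C)CC[C@]2(C)CCC(C)(C)C[C@H]2[C@@H]1CC=O
F8 | step 18 | dimethylphenylsilyl enol ether (C1=C2–OSi) | C/C1=C(\O[Si](C)(C)c2ccccc2)[C@H](OCc2ccccc2)[C@@H](O[Si](CC)(CC)CC)[C@@]2(C)CC[C@]3(C)CCC(C)(C)C[C@H]3[C@@H]2CC1
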